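**Retrosynthetic overview**

- Feature: ring A carries oxygen on all four non-fusion carbons C5, C6, C7 and C8. These are the four carbons of dimethyl squarate, while the fusion carbons C4a and C8a are C3 and C2 of a preformed 6-aryl-4-pyranone (ring C).
- Agehoustin C ⇐ O-debenzylation and O-methylation of the 3'-benzyloxy-8-hydroxyflavone ⇐ thermal ring expansion (C8–C8a bond, ring A) of a 4-(pyranon-3-yl)-2,3,4-trimethoxycyclobutenone.
- Cyclobutenone ⇐ dimethyl squarate + 5-magnesiated 2-aryl-4-pyranone (from the 5-iodide), then O-methylation.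
- Iodopyranone ⇐ ring B aroyl chloride + lithium enolate of 3-iodo-4-methoxybut-3-en-2-one, then acid cyclization. Aroyl chloride ⇐ 1,2,4-trimethoxybenzene by ortho-lithiation/oxidation at C3, acetate-controlled bromination and carboxylation.
- Ring order: ring B (purchased arene), ring C (pyranone), ring A last (electrocyclization).

Key step: step 12

Remark on the chemistry: iodine is taken as the halogen on the pyranone, because iodine–magnesium exchange runs at −40 °C, cold enough to outrun ring opening of the metalated pyranone. The (Z) geometry written for the iodoenone is the expected one and has no bearing on the later cyclization.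

**Route**

Step 1
Reactants: 1 1,2,4-trimethoxybenzene
Product: 4 2,3,6-trimethoxyphenol, via (2,3,6-trimethoxyphenyl)lithium 2 (not isolated), via lithium trimethoxy(2,3,6-trimethoxyphenyl)borate 3 (not isolated)
Conditions: n-BuLi, TMEDA, THF, 0 °C; B(OMe)3, −78 °C to rt; AcOH, 30% aq. H2O2, 0 °C to rt
Reagents that add atoms: hydrogen peroxide, OO
Why: Directed ortho-metalation should take place at C3, the C–H flanked by the 2- and 4-methoxy groups, and borylation followed by peroxide oxidation (aryl shift from boron to oxygen) turns the aryllithium into the phenol.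

Step 2
Reactants: 4 2,3,6-trimethoxyphenol
Product: 5 2,3,6-trimethoxyphenyl acetate
Conditions: Ac2O, pyridine, DMAP (cat.), CH2Cl2, rt
Reagents that add atoms: acetic anhydride, CC(=O)OC(C)=O
Why: DMAP-catalysed O-acylation converts the strongly donating hydroxyl into a weakly donating acyloxy group, so that it no longer directs the following substitution.

Step 3
Reactants: 5 2,3,6-trimethoxyphenyl acetate
Product: 6 3-bromo-2,5,6-trimethoxyphenyl acetate
Conditions: NBS (1.0 equiv), MeCN, 0 °C to rt
Reagents that add atoms: N-bromosuccinimide, O=C1CCC(=O)N1Br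
Why: Electrophilic aromatic bromination should go to C5 of 5 (ortho to the 6-methoxy and para to the 2-methoxy group) in preference to C4 (para to the acetoxy group), because an ether oxygen is a far better para donor than an ester oxygen; this puts bromine meta to the masked phenol.

Step 4
Reactants: 6 3-bromo-2,5,6-trimethoxyphenyl acetate
Product: 8 3-(benzyloxy)-1-bromo-2,4,5-trimethoxybenzene, via 3-bromo-2,5,6-trimethoxyphenol 7 (not isolated)
Conditions: K2CO3, MeOH, rt; evaporate; BnBr, DMF, rt
Reagents that add atoms: benzyl bromide, BrCc1ccccc1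
Why: Base-catalysed transesterification removes the aryl acetate, and Williamson etherification of the phenoxide installs the benzyl group that is to last until the final step.

Step 5
Reactants: 8 3-(benzyloxy)-1-bromo-2,4,5-trimethoxybenzene
Product: 10 3-(benzyloxy)-2,4,5-trimethoxybenzoic acid, via [3-(benzyloxy)-2,4,5-trimethoxyphenyl]lithium 9 (not isolated)
Conditions: n-BuLi, THF, −78 °C; CO2; aq. HCl
Reagents that add atoms: carbon dioxide, O=C=O
Why: Bromine–lithium exchange at −78 °C is much faster than any attack on the benzyl ether, and carboxylation of the aryllithium gives the acid at the carbon that bore bromine.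

Step 6
Reactants: 10 3-(benzyloxy)-2,4,5-trimethoxybenzoic acid
Product: 11 3-(benzyloxy)-2,4,5-trimethoxybenzoyl chloride
Conditions: (COCl)2, DMF (cat.), CH2Cl2, 0 °C to rt; evaporate
Reagents that add atoms: oxalyl chloride, O=C(Cl)C(Cl)=O
Why: Acid chloride formation through the Vilsmeier-type chloroiminium catalyst is neutral enough to leave the aryl ethers untouched, and the product is used crude.

Step 7
Reactants: 12 (E)-4-methoxybut-3-en-2-one
Product: 14 (Z)-3-iodo-4-methoxybut-3-en-2-one, via 4-chloro-3-iodo-4-methoxybutan-2-one 13 (not isolated)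
Conditions: ICl, CH2Cl2, −78 to 0 °C; Et3N, 0 °C to rt
Reagents that add atoms: iodine monochloride, ClI
Why: Electrophilic addition of ICl to the enol ether double bond (iodine to the α-carbon, chloride to the oxocarbenium carbon) followed by base-induced elimination of HCl should restore the push–pull alkene as the α-iodo enone.

Step 8
Reactants: 14 (Z)-3-iodo-4-methoxybut-3-en-2-one (2.1 equiv); 11 3-(benzyloxy)-2,4,5-trimethoxybenzoyl chloride
Product: 16 (4Z)-1-[3-(benzyloxy)-2,4,5-trimethoxyphenyl]-4-iodo-5-methoxypent-4-ene-1,3-dione, via lithium (Z)-3-iodo-4-methoxybuta-1,3-dien-2-olate 15 (not isolated)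
Conditions: LiN(SiMe3)2 (2.1 equiv), THF, −78 °C; 11, −78 to −30 °C; aq. NH4Cl
Reagents that add atoms: none
Why: Crossed Claisen-type C-acylation of the kinetic methyl-ketone lithium enolate by the aroyl chloride gives the β-diketone, the second equivalent of enolate taking up the proton of the more acidic product.

Step 9
Reactants: 16 (4Z)-1-[3-(benzyloxy)-2,4,5-trimethoxyphenyl]-4-iodo-5-methoxypent-4-ene-1,3-dione
Product: 17 2-[3-(benzyloxy)-2,4,5-trimethoxyphenyl]-5-iodo-4H-pyran-4-one
Conditions: TFA (5 equiv), CH2Cl2, 0 °C to rt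
Reagents that add atoms: none
Why: Acid-catalysed 6-endo oxa-Michael addition of the enol oxygen to the β-methoxy enone and loss of methanol (addition–elimination) should close ring C as the 4-pyranone, under conditions too mild to cleave the benzyl ether.

Step 10
Reactants: 17 2-[3-(benzyloxy)-2,4,5-trimethoxyphenyl]-5-iodo-4H-pyran-4-one; 18 dimethyl squarate (3,4-dimethoxycyclobut-3-ene-1,2-dione)
Product: 20 4-{6-[3-(benzyloxy)-2,4,5-trimethoxyphenyl]-4-oxo-4H-pyran-3-yl}-4-hydroxy-2,3-dimethoxycyclobut-2-en-1-one (racemic), via {6-[3-(benzyloxy)-2,4,5-trimethoxyphenyl]-4-oxo-4H-pyran-3-yl}magnesium chloride 19 (not isolated)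
Conditions: i-PrMgCl·LiCl (1.05 equiv), THF, −40 °C, 15 min; cannulate into 18 (1.3 equiv), THF, −78 °C; −78 to −40 °C; aq. NH4Cl
Reagents that add atoms: none
Why: Iodine–magnesium exchange at the α-carbon of the vinylogous ester should be fast at −40 °C, where the β-oxygenated alkenylmagnesium does not yet fragment, and Grignard 1,2-addition to one of the two equivalent, highly electrophilic squarate carbonyls gives the tertiary alcohol as a racemate, whose stereocentre disappears in step 12.

Step 11
Reactants: 20 4-{6-[3-(benzyloxy)-2,4,5-trimethoxyphenyl]-4-oxo-4H-pyran-3-yl}-4-hydroxy-2,3-dimethoxycyclobut-2-en-1-one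
Product: 21 4-{6-[3-(benzyloxy)-2,4,5-trimethoxyphenyl]-4-oxo-4H-pyran-3-yl}-2,3,4-trimethoxycyclobut-2-en-1-one (racemic)
Conditions: MeI (excess), Ag2O, MeCN, rt, dark
Reagents that add atoms: iodomethane, CI
Why: Purdie methylation etherifies the tertiary alcohol without a strong base, which would open the α-hydroxycyclobutenone by retro-aldol cleavage.

Step 12
Reactants: 21 4-{6-[3-(benzyloxy)-2,4,5-trimethoxyphenyl]-4-oxo-4H-pyran-3-yl}-2,3,4-trimethoxycyclobut-2-en-1-one
Product: 24 3'-benzyloxy-8-hydroxy-5,6,7,2',4',5'-hexamethoxyflavone, via dienylketene 22 (not isolated), via 8a-H cyclohexadienone 23 (not isolated)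
Conditions: degassed toluene (0.02 M), 110 °C, sealed vessel
Reagents that add atoms: none
Why: Heating should open the cyclobutenone by conrotatory four-electron electrocyclic cleavage of the bond between the carbonyl carbon and the quaternary carbon to give dienylketene 22; the methoxy donor on the quaternary carbon rotates outward (torquoselectivity), so the pyranonyl group turns inward and lies cis to the ketene. The ketene carbon, the two methoxy-bearing alkene carbons, the former quaternary carbon and the pyranone C3=C2 bond then form a hexatriene that closes by thermal disrotatory six-electron electrocyclization, which makes the C8–C8a bond and ring A as dienone 23. A proton shift from C8a to the C8 oxygen, driven by aromatization of ring A and restoration of the pyranone, gives phenol 24. The closest known reaction is the Moore rearrangement of 4-aryl-, 4-heteroaryl- and 4-alkenyl-4-alkoxycyclobutenones; the weakly aromatic pyranone double bond should behave like the easier alkenyl case. No stereocentre is formed, since the quaternary carbon of 21 becomes the sp2 carbon C5. The step needs closure at the pyranone C2–H carbon, which is the only hydrogen-bearing ring carbon next to the point of attachment (the other neighbour is the carbonyl carbon), and high dilution without nucleophiles keeps the ketene from being intercepted.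

Step 13
Reactants: 24 3'-benzyloxy-8-hydroxy-5,6,7,2',4',5'-hexamethoxyflavone
Product: 25 3'-benzyloxy-5,6,7,8,2',4',5'-heptamethoxyflavone
Conditions: MeI, K2CO3, acetone, reflux
Reagents that add atoms: iodomethane, CI
Why: Williamson methylation of the flanked but acidic C8 phenol completes the tetramethoxy pattern of ring A under conditions that flavones tolerate.

Step 14
Reactants: 25 3'-benzyloxy-5,6,7,8,2',4',5'-heptamethoxyflavone
Product: 26 agehoustin C (3'-hydroxy-5,6,7,8,2',4',5'-heptamethoxyflavone)
Conditions: H2 (1 atm), palladium on carbon (10% Pd/C), EtOAc–MeOH, rt, stopped at one equivalent of H2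
Reagents that add atoms: none
Why: Catalytic hydrogenolysis cleaves the benzyl aryl ether selectively, the methyl ethers being inert and the conjugated C2=C3 bond of ring C being reduced much more slowly.

**Compound list**

1 | 1,2,4-trimethoxybenzene | COc1ccc(OC)c(OC)c1 | starting material
2 | (2,3,6-trimethoxyphenyl)lithium (formed in the flask) | COc1ccc(OC)c(OC)c1[Li] | intermediate
3 | lithium trimethoxy(2,3,6-trimethoxyphenyl)borate (formed in the flask) | [Li+].COc1ccc(OC)c(OC)c1[B-](OC)(OC)OC | intermediate
4 | 2,3,6-trimethoxyphenol | COc1ccc(OC)c(OC)c1O | intermediate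
5 | 2,3,6-trimethoxyphenyl acetate | COc1ccc(OC)c(OC)c1OC(C)=O | intermediate
6 | 3-bromo-2,5,6-trimethoxyphenyl acetate | COc1c(Br)cc(OC)c(OC)c1OC(C)=O | intermediate
7 | 3-bromo-2,5,6-trimethoxyphenol (formed in the flask) | COc1c(Br)cc(OC)c(OC)c1O | intermediate
8 | 3-(benzyloxy)-1-bromo-2,4,5-trimethoxybenzene | COc1cc(Br)c(OC)c(OCc2ccccc2)c1OC | intermediate
9 | [3-(benzyloxy)-2,4,5-trimethoxyphenyl]lithium (formed in the flask) | [Li]c1cc(OC)c(OC)c(OCc2ccccc2)c1OC | intermediate
10 | 3-(benzyloxy)-2,4,5-trimethoxybenzoic acid | COc1cc(C(=O)O)c(OC)c(OCc2ccccc2)c1OC | intermediate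
11 | 3-(benzyloxy)-2,4,5-trimethoxybenzoyl chloride | COc1cc(C(Cl)=O)c(OC)c(OCc2ccccc2)c1OC | intermediate
12 | (E)-4-methoxybut-3-en-2-one | CO/C=C/C(C)=O | starting material
13 | 4-chloro-3-iodo-4-methoxybutan-2-one (diastereomer mixture, formed in the flask) | COC(Cl)C(I)C(C)=O | intermediate
14 | (Z)-3-iodo-4-methoxybut-3-en-2-one | CO/C=C(\I)C(C)=O | intermediate
15 | lithium (Z)-3-iodo-4-methoxybuta-1,3-dien-2-olate (formed in the flask) | CO/C=C(\I)C(=C)O[Li] | intermediate
16 | (4Z)-1-[3-(benzyloxy)-2,4,5-trimethoxyphenyl]-4-iodo-5-methoxypent-4-ene-1,3-dione | CO/C=C(\I)C(=O)CC(=O)c1cc(OC)c(OC)c(OCc2ccccc2)c1OC | intermediate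
17 | 2-[3-(benzyloxy)-2,4,5-trimethoxyphenyl]-5-iodo-4H-pyran-4-one | COc1cc(-c2cc(=O)c(I)co2)c(OC)c(OCc3ccccc3)c1OC | intermediate
18 | dimethyl squarate (3,4-dimethoxycyclobut-3-ene-1,2-dione) | COC1=C(OC)C(=O)C1=O | starting material
19 | {6-[3-(benzyloxy)-2,4,5-trimethoxyphenyl]-4-oxo-4H-pyran-3-yl}magnesium chloride (formed in the flask) | COc1cc(-c2cc(=O)c([Mg]Cl)co2)c(OC)c(OCc3ccccc3)c1OC | intermediate
20 | 4-{6-[3-(benzyloxy)-2,4,5-trimethoxyphenyl]-4-oxo-4H-pyran-3-yl}-4-hydroxy-2,3-dimethoxycyclobut-2-en-1-one (racemic) | COC1=C(OC)C(O)(c2coc(-c3cc(OC)c(OC)c(OCc4ccccc4)c3OC)cc2=O)C1=O | intermediate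
21 | 4-{6-[3-(benzyloxy)-2,4,5-trimethoxyphenyl]-4-oxo-4H-pyran-3-yl}-2,3,4-trimethoxycyclobut-2-en-1-one (racemic) | COC1=C(OC)C(OC)(c2coc(-c3cc(OC)c(OC)c(OCc4ccccc4)c3OC)cc2=O)C1=O | intermediate
22 | (Z)-dienylketene: 2,3,4-trimethoxy-4-(6-aryl-4-oxo-4H-pyran-3-yl)buta-1,3-dien-1-one, aryl = 3-(benzyloxy)-2,4,5-trimethoxyphenyl, pyranonyl cis to the ketene-bearing carbon (formed in the flask) | O=C=C(OC)/C(OC)=C(/OC)c1coc(-c2cc(OC)c(OC)c(OCc3ccccc3)c2OC)cc1=O | intermediate
23 | 2-[3-(benzyloxy)-2,4,5-trimethoxyphenyl]-5,6,7-trimethoxy-8aH-chromene-4,8-dione (racemic, formed in the flask) | COC1=C(OC)C(OC)=C2C(=O)C=C(c3cc(OC)c(OC)c(OCc4ccccc4)c3OC)OC2C1=O | intermediate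
24 | 3'-benzyloxy-8-hydroxy-5,6,7,2',4',5'-hexamethoxyflavone | COc1c(OC)c(OC)c2c(=O)cc(-c3cc(OC)c(OC)c(OCc4ccccc4)c3OC)oc2c1O | intermediate
25 | 3'-benzyloxy-5,6,7,8,2',4',5'-heptamethoxyflavone | COc1cc(-c2cc(=O)c3c(OC)c(OC)c(OC)c(OC)c3o2)c(OC)c(OCc2ccccc2)c1OC | intermediate
26 | agehoustin C (3'-hydroxy-5,6,7,8,2',4',5'-heptamethoxyflavone) | COc1cc(-c2cc(=O)c3c(OC)c(OC)c(OC)c(OC)c3o2)c(OC)c(O)c1OC | target

**Step count**

Total: 14 steps. Longest linear sequence: 13 steps (steps 1 to 6 and 8 to 14; step 7 is a one-step side branch).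

**Steps most likely to fail**

Step 12. The dienylketene may revert to the cyclobutenone or decompose faster than it closes onto the pyranone carbon, since that carbon is an electron-poor position of a heterocycle not yet tried in this ring expansion. The fallback builds ring A by classical flavone chemistry; it sets out from phenol 4 and acid chloride 11 and comes back at 25.
- Para-bromination of 4 (NBS, CH2Cl2, −20 °C) should give 4-bromo-2,3,6-trimethoxyphenol F1.
- Methylation (MeI, K2CO3, acetone) gives 1-bromo-2,3,4,5-tetramethoxybenzene F2.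
- Hydroxylation of the aryl bromide (KOH, Pd2(dba)3 as zerovalent palladium source, t-BuXPhos, dioxane–water, 100 °C) gives 2,3,4,5-tetramethoxyphenol F3.
- Ortho-acetylation at its only free ring position (Ac2O, BF3·OEt2, 80 °C, Fries-type) gives 1-(2-hydroxy-3,4,5,6-tetramethoxyphenyl)ethan-1-one F4.
- Esterification with 11 (pyridine, DMAP, CH2Cl2) gives 2-acetyl-3,4,5,6-tetramethoxyphenyl 3-(benzyloxy)-2,4,5-trimethoxybenzoate F5.
- Baker–Venkataraman rearrangement (KOH, pyridine, 50 °C) gives 1-[3-(benzyloxy)-2,4,5-trimethoxyphenyl]-3-(2-hydroxy-3,4,5,6-tetramethoxyphenyl)propane-1,3-dione F6.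
- Cyclodehydration (TsOH, toluene, 80 °C) then gives 25.

Step 10. The magnesiated pyranone may fragment by β-elimination of the ring oxygen, or the exchange reagent may attack the pyranone, before addition to the squarate takes place. The fallback keeps the squarate-based ring expansion but uses a robust alkenyllithium and closes ring C afterwards; it sets out from dimethyl squarate 18 and comes back at 25.
- Methyl vinyl ether and t-BuLi (THF, −78 to 0 °C) give 1-methoxyvinyllithium F7.
- Addition to 18 at −78 °C gives 4-hydroxy-2,3-dimethoxy-4-(1-methoxyethenyl)cyclobut-2-en-1-one F8.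
- Ag2O/MeI gives 2,3,4-trimethoxy-4-(1-methoxyethenyl)cyclobut-2-en-1-one F9.
- Thermolysis in toluene at 110 °C (the alkenyl case of the same ring expansion, closure onto the CH2 terminus) should give 2,3,4,5-tetramethoxyphenol F3.
- From F3 the sequence of the first fallback through F4, F5 and F6 leads to 25.

Step 3. Regiocontrol may be lost, with bromine entering para to the acetoxy group or twice. The fallback fixes the position with a blocking bromine and a deprotonation at the only remaining ring hydrogen; it sets out from phenol 4 and comes back at acid 10.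
- Bromination of the free phenol para to the hydroxyl gives 4-bromo-2,3,6-trimethoxyphenol F1, as in the first fallback.
- Benzylation (BnBr, K2CO3, DMF) gives 2-(benzyloxy)-5-bromo-1,3,4-trimethoxybenzene F10.
- LiN(i-Pr)2 (THF, −78 °C) removes the single ring hydrogen, flanked by bromine and methoxy, to give [3-(benzyloxy)-6-bromo-2,4,5-trimethoxyphenyl]lithium F11.
- CO2 converts F11 into 3-(benzyloxy)-6-bromo-2,4,5-trimethoxybenzoic acid F12.
- n-BuLi (2.2 equiv, THF, −78 °C) gives lithium 3-(benzyloxy)-6-lithio-2,4,5-trimethoxybenzoate F13 by deprotonation and bromine–lithium exchange, and protonation with MeOH and aq. HCl gives 10.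

**Further compounds**

F1 | step 12 | 4-bromo-2,3,6-trimethoxyphenol | COc1cc(Br)c(OC)c(OC)c1O
F2 | step 12 | 1-bromo-2,3,4,5-tetramethoxybenzene | COc1cc(Br)c(OC)c(OC)c1OC
F3 | step 12 | 2,3,4,5-tetramethoxyphenol | COc1cc(O)c(OC)c(OC)c1OC
F4 | step 12 | 1-(2-hydroxy-3,4,5,6-tetramethoxyphenyl)ethan-1-one | CC(=O)c1c(O)c(OC)c(OC)c(OC)c1OC
F5 | step 12 | 2-acetyl-3,4,5,6-tetramethoxyphenyl 3-(benzyloxy)-2,4,5-trimethoxybenzoate | CC(=O)c1c(OC(=O)c2cc(OC)c(OC)c(OCc3ccccc3)c2OC)c(OC)c(OC)c(OC)c1OC
F6 | step 12 | 1-[3-(benzyloxy)-2,4,5-trimethoxyphenyl]-3-(2-hydroxy-3,4,5,6-tetramethoxyphenyl)propane-1,3-dione | COc1cc(C(=O)CC(=O)c2c(O)c(OC)c(OC)c(OC)c2OC)c(OC)c(OCc3ccccc3)c1OC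
F7 | step 10 | 1-methoxyvinyllithium | [Li]C(=C)OC
F8 | step 10 | 4-hydroxy-2,3-dimethoxy-4-(1-methoxyethenyl)cyclobut-2-en-1-one (racemic) | COC(=C)C1(O)C(OC)=C(OC)C1=O
F9 | step 10 | 2,3,4-trimethoxy-4-(1-methoxyethenyl)cyclobut-2-en-1-one (racemic) | COC(=C)C1(OC)C(OC)=C(OC)C1=O
F10 | step 3 | 2-(benzyloxy)-5-bromo-1,3,4-trimethoxybenzene | COc1cc(Br)c(OC)c(OC)c1OCc2ccccc2
F11 | step 3 | [3-(benzyloxy)-6-bromo-2,4,5-trimethoxyphenyl]lithium | COc1c([Li])c(Br)c(OC)c(OC)c1OCc2ccccc2
F12 | step 3 | 3-(benzyloxy)-6-bromo-2,4,5-trimethoxybenzoic acid | COc1c(C(=O)O)c(Br)c(OC)c(OC)c1OCc2ccccc2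
F13 | step 3 | lithium 3-(benzyloxy)-6-lithio-2,4,5-trimethoxybenzoate | COc1c(C(=O)O[Li])c([Li])c(OC)c(OC)c1OCc2ccccc2
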